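**Retrosynthetic overview**

1. Sanggenol A 26 comes from its tetra-MOM ether 25 by acidic removal of four MOM groups as the last step.
2. Ring C of 25 is made by an aryne annulation that forms O1–C8a and then closes the ring at C4–C4a in one flask. The partners are the (S)-β-hydroxy morpholine amide 11 (ring B plus C2–C3–C4) and 3,5-bis(methoxymethoxy)benzyne (ring A); the C2–O bond of 11 is never broken.
3. Enabling feature: O1 and C4 sit on the adjacent ring-A carbons C8a and C4a, and the C5 oxygen flanks C4a, so the aryne is polarised for O-attack at C8a with the carbanion at C4a. O1–C2–C3–C4(=O) is a β-oxy carbonyl (acetate aldol) unit.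
4. 11 comes from asymmetric transfer hydrogenation of β-keto amide 10, made by Claisen condensation on benzoate 7, itself from resorcinol by two directed ortho-lithiations (geranyl at C3', carboxyl at C1'). Aryne precursor 20 comes from phloroglucinol by carbamate-directed ortho-silylation.
5. Ring order: rings A and B are bought as arenes; ring C is the only ring formed (step 10).

Key step: step 10

Assumption: the anionic intermediates of step 10 are drawn as sodium salts although tetrabutylammonium is also present, and the salt of a product that is only protonated on work-up is not numbered separately.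

**Route**

Step 1
Reactants: 1 resorcinol
Product: 2 1,3-bis(methoxymethoxy)benzene
Conditions: NaH (2.2 equiv), DMF, 0 °C; MOMCl, 0 °C→rt
Reagents that add atoms: chloromethyl methyl ether (MOMCl), COCCl
Why: Williamson-type O-alkylation of the resorcinol dianion by the hard electrophile MOMCl should give the bis-acetal cleanly, and the MOM groups later serve as ortho-directing groups.

Step 2
Reactants: 2 1,3-bis(methoxymethoxy)benzene; 3 geranyl bromide
Product: 5 2-geranyl-1,3-bis(methoxymethoxy)benzene, via 2-lithio-1,3-bis(methoxymethoxy)benzene 4 (not isolated)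
Conditions: n-BuLi, THF, 0 °C→rt; then geranyl bromide 3, CuBr·SMe2 (5 mol%), −78 °C→rt
Reagents that add atoms: none
Why: Directed ortho-metalation occurs at C2 between the two cooperating OMOM groups, and copper-assisted SN2 allylation of the aryllithium by the primary allylic bromide should give the linear product with the (E)-alkene of geranyl bromide unchanged.

Step 3
Reactants: 5 2-geranyl-1,3-bis(methoxymethoxy)benzene
Product: 7 methyl 3-geranyl-2,4-bis(methoxymethoxy)benzoate, via aryllithium 6 (not isolated)
Conditions: s-BuLi, TMEDA, THF, −78 °C; then cannulation into ClCO2Me (3 equiv), THF, −78 °C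
Reagents that add atoms: methyl chloroformate, COC(=O)Cl
Why: A second directed ortho-metalation under kinetic conditions should lithiate the ring position ortho to one OMOM group (C4 and C6 are equivalent), and inverse addition to excess methyl chloroformate acylates the aryllithium without over-addition.

Step 4
Reactants: 7 methyl 3-geranyl-2,4-bis(methoxymethoxy)benzoate; 8 N-acetylmorpholine
Product: 10 1-[3-geranyl-2,4-bis(methoxymethoxy)phenyl]-3-(morpholin-4-yl)propane-1,3-dione, via lithium enolate 9 (not isolated)
Conditions: 8, LDA (2.2 equiv), THF, −78 °C; then 7, −78→0 °C; AcOH quench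
Reagents that add atoms: none
Why: Crossed Claisen condensation, in which the amide enolate 9 adds to the ester and methoxide leaves, while the second equivalent of base holds the product as its unreactive enolate until the quench.

Step 5
Reactants: 10 1-[3-geranyl-2,4-bis(methoxymethoxy)phenyl]-3-(morpholin-4-yl)propane-1,3-dione
Product: 11 (3S)-3-hydroxy-3-[3-geranyl-2,4-bis(methoxymethoxy)phenyl]-1-(morpholin-4-yl)propan-1-one
Conditions: RuCl[(S,S)-TsDPEN](p-cymene) (1 mol%), HCO2H/Et3N (5:2), EtOAc, 30 °C
Reagents that add atoms: none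
Why: Noyori–Ikariya asymmetric transfer hydrogenation, in which the (S,S)-TsDPEN ruthenium hydride attacks the aryl ketone face that places the arene under the cymene ligand (CH/π contact), should give the (S)-carbinol, the sense known for aryl ketones and β-keto esters and amides, while the geranyl alkenes and MOM acetals are inert to this outer-sphere hydride transfer.

Step 6
Reactants: 12 phloroglucinol
Product: 13 3,5-bis(methoxymethoxy)phenol
Conditions: MOMCl (2.1 equiv), i-Pr2NEt, CH2Cl2/DMF, 0 °C→rt; chromatography
Reagents that add atoms: chloromethyl methyl ether (MOMCl), COCCl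
Why: Statistical O-alkylation of the threefold-symmetric triol, in which every bis-ether is the same compound, so chromatography only has to separate it from the mono- and tris-ethers.

Step 7
Reactants: 13 3,5-bis(methoxymethoxy)phenol
Product: 14 3,5-bis(methoxymethoxy)phenyl N-isopropylcarbamate
Conditions: i-PrNCO, Et3N (cat.), CH2Cl2, rt
Reagents that add atoms: isopropyl isocyanate, CC(C)N=C=O
Why: Base-catalysed addition of the phenol to the isocyanate (carbamoylation) installs a strong ortho-directing group that can later be removed by E1cB fragmentation.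

Step 8
Reactants: 14 3,5-bis(methoxymethoxy)phenyl N-isopropylcarbamate
Product: 18 3,5-bis(methoxymethoxy)-2-(trimethylsilyl)phenyl N-isopropylcarbamate, via N-silyl carbamate 15 (not isolated), via aryllithium 16 (not isolated), via disilyl carbamate 17 (not isolated)
Conditions: TBSOTf, TMEDA, Et2O, 0 °C→rt; n-BuLi, TMEDA, −78 °C; TMSCl, −78 °C→rt; aq. NH4Cl
Reagents that add atoms: chlorotrimethylsilane, C[Si](C)(C)Cl
Why: Carbamate-directed ortho-metalation (Snieckus type) after in situ N-silylation should occur at C2, the position activated by both the carbamate and an OMOM group, and the aryllithium is trapped by TMSCl before the labile N–Si bond is hydrolysed on work-up.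

Step 9
Reactants: 18 3,5-bis(methoxymethoxy)-2-(trimethylsilyl)phenyl N-isopropylcarbamate
Product: 20 3,5-bis(methoxymethoxy)-2-(trimethylsilyl)phenyl trifluoromethanesulfonate, via 3,5-bis(methoxymethoxy)-2-(trimethylsilyl)phenol 19 (not isolated)
Conditions: Et2NH, DBU, MeCN, 40 °C; then PhNTf2, rt
Reagents that add atoms: N-phenylbis(trifluoromethanesulfonimide) (PhNTf2), O=S(=O)(N(c1ccccc1)S(=O)(=O)C(F)(F)F)C(F)(F)F
Why: DBU-induced E1cB loss of isopropyl isocyanate (scavenged by Et2NH) frees the phenoxide, which is sulfonylated in the same flask by PhNTf2 to give the ortho-silylaryl triflate, a Kobayashi-type aryne precursor.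

Step 10
Reactants: 11 (3S)-3-hydroxy-3-[3-geranyl-2,4-bis(methoxymethoxy)phenyl]-1-(morpholin-4-yl)propan-1-one; 20 3,5-bis(methoxymethoxy)-2-(trimethylsilyl)phenyl trifluoromethanesulfonate
Product: 25 (2S)-2-[3-geranyl-2,4-bis(methoxymethoxy)phenyl]-5,7-bis(methoxymethoxy)chroman-4-one, via sodium alkoxide 21 (not isolated), via 3,5-bis(methoxymethoxy)benzyne 22 (not isolated), via aryl carbanion 23 (not isolated), via hemiaminal alkoxide 24 (not isolated)
Conditions: NaH (1.05 equiv), THF, 0 °C; Bu4N[Ph3SiF2] (TBAT, 1.5 equiv), then 20 (1.3 equiv) in THF over 1 h, 0 °C→rt; AcOH/H2O, 0 °C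
Reagents that add atoms: none
Why: Proposed new method: fluoride unmasks aryne 22 from 20, the alkoxide oxygen of 21 adds to the aryne carbon remote from the flanking OMOM group (the future C8a), and the resulting aryl carbanion 23, located at the future C4a next to that OMOM group, attacks the morpholine amide carbonyl (the future C4) to give hemiaminal alkoxide 24, which collapses to the ketone only on the acidic quench. The closest known reaction types are the aryne annulation of methyl salicylates to xanthones (O-arylation followed by intramolecular acyl substitution) and the insertion of arynes into the N–C(=O) bond of amides, but a secondary alkoxide paired with a carboxamide acceptor has not been used in this way. Ring C is closed by a 6-exo-trig addition of the C4a carbanion to the C4 carbonyl, which forms the C4–C4a bond directly after the O1–C8a bond in the same flask. No stereocenter is created: C2 is carried over from 11 with retention because its C–O bond is never broken, and the transient C4 hemiaminal centre disappears on hydrolysis. The step needs regioselective O-attack on the aryne, which the inductive and distortion effect of the C5 oxygen should secure (nucleophiles add to the distal carbon of 3-alkoxyarynes), and it needs acylation to beat protonation of 23, which the aprotic medium and the six-membered transition state should secure. Loss of configuration by E1cB opening of ring C is blocked because the product stays masked as 24, which has no acidic C3–H, until the cold acetic acid quench, and any silyl transfer to the alkoxide is reversed by the excess fluoride.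

Step 11
Reactants: 25 (2S)-2-[3-geranyl-2,4-bis(methoxymethoxy)phenyl]-5,7-bis(methoxymethoxy)chroman-4-one
Product: 26 sanggenol A
Conditions: HCl (3 M aq.)/MeOH 1:10, 35 °C
Reagents that add atoms: none
Why: Acid-catalysed transacetalisation of the four aryl MOM acetals to dimethoxymethane, the usual end-game for prenylated and geranylated flavanones, should leave the trisubstituted alkenes and the C2 stereocenter untouched at this low acidity and temperature.

**Compound list**

Geranyl = (2E)-3,7-dimethylocta-2,6-dien-1-yl; MOM = methoxymethyl.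

1 | resorcinol | Oc1cccc(O)c1 | starting material
2 | 1,3-bis(methoxymethoxy)benzene | COCOc1cccc(OCOC)c1 | intermediate
3 | geranyl bromide, (2E)-1-bromo-3,7-dimethylocta-2,6-diene | CC(C)=CCC/C(C)=C/CBr | starting material
4 | 2-lithio-1,3-bis(methoxymethoxy)benzene | [Li]c1c(OCOC)cccc1OCOC | intermediate
5 | 2-geranyl-1,3-bis(methoxymethoxy)benzene | CC(C)=CCC/C(C)=C/Cc1c(OCOC)cccc1OCOC | intermediate
6 | 3-geranyl-2,4-bis(methoxymethoxy)phenyllithium | CC(C)=CCC/C(C)=C/Cc1c(OCOC)ccc([Li])c1OCOC | intermediate
7 | methyl 3-geranyl-2,4-bis(methoxymethoxy)benzoate | CC(C)=CCC/C(C)=C/Cc1c(OCOC)ccc(C(=O)OC)c1OCOC | intermediate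
8 | N-acetylmorpholine | CC(=O)N1CCOCC1 | starting material
9 | lithium enolate of N-acetylmorpholine | [Li]OC(=C)N1CCOCC1 | intermediate
10 | 1-[3-geranyl-2,4-bis(methoxymethoxy)phenyl]-3-(morpholin-4-yl)propane-1,3-dione | CC(C)=CCC/C(C)=C/Cc1c(OCOC)ccc(C(=O)CC(=O)N2CCOCC2)c1OCOC | intermediate
11 | (3S)-3-hydroxy-3-[3-geranyl-2,4-bis(methoxymethoxy)phenyl]-1-(morpholin-4-yl)propan-1-one | CC(C)=CCC/C(C)=C/Cc1c(OCOC)ccc([C@@H](O)CC(=O)N2CCOCC2)c1OCOC | intermediate
12 | phloroglucinol | Oc1cc(O)cc(O)c1 | starting material
13 | 3,5-bis(methoxymethoxy)phenol | COCOc1cc(O)cc(OCOC)c1 | intermediate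
14 | 3,5-bis(methoxymethoxy)phenyl N-isopropylcarbamate | CC(C)NC(=O)Oc1cc(OCOC)cc(OCOC)c1 | intermediate
15 | 3,5-bis(methoxymethoxy)phenyl N-(tert-butyldimethylsilyl)-N-isopropylcarbamate | CC(C)N(C(=O)Oc1cc(OCOC)cc(OCOC)c1)[Si](C)(C)C(C)(C)C | intermediate
16 | 2-lithio derivative of 15 (lithium between the carbamate oxygen and an OMOM group) | CC(C)N(C(=O)Oc1cc(OCOC)cc(OCOC)c1[Li])[Si](C)(C)C(C)(C)C | intermediate
17 | 3,5-bis(methoxymethoxy)-2-(trimethylsilyl)phenyl N-(tert-butyldimethylsilyl)-N-isopropylcarbamate | CC(C)N(C(=O)Oc1cc(OCOC)cc(OCOC)c1[Si](C)(C)C)[Si](C)(C)C(C)(C)C | intermediate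
18 | 3,5-bis(methoxymethoxy)-2-(trimethylsilyl)phenyl N-isopropylcarbamate | CC(C)NC(=O)Oc1cc(OCOC)cc(OCOC)c1[Si](C)(C)C | intermediate
19 | 3,5-bis(methoxymethoxy)-2-(trimethylsilyl)phenol | Oc1cc(OCOC)cc(OCOC)c1[Si](C)(C)C | intermediate
20 | 3,5-bis(methoxymethoxy)-2-(trimethylsilyl)phenyl trifluoromethanesulfonate | COCOc1cc(OCOC)c([Si](C)(C)C)c(OS(=O)(=O)C(F)(F)F)c1 | intermediate
21 | sodium alkoxide of 11, (S) | CC(C)=CCC/C(C)=C/Cc1c(OCOC)ccc([C@@H]([O-])CC(=O)N2CCOCC2)c1OCOC.[Na+] | intermediate
22 | 3,5-bis(methoxymethoxy)benzyne | COCOC1=CC(OCOC)=CC#C1 | intermediate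
23 | aryl carbanion from O-addition of 21 to 22, (S), carbanion between the ether oxygen and an OMOM group | CC(C)=CCC/C(C)=C/Cc1c(OCOC)ccc([C@@H](Oc2cc(OCOC)cc(OCOC)[c-]2)CC(=O)N2CCOCC2)c1OCOC.[Na+] | intermediate
24 | sodium (2S)-2-[3-geranyl-2,4-bis(methoxymethoxy)phenyl]-5,7-bis(methoxymethoxy)-4-(morpholin-4-yl)chroman-4-olate (C4 configuration not defined) | CC(C)=CCC/C(C)=C/Cc1c(OCOC)ccc([C@@H]2CC([O-])(N3CCOCC3)c3c(OCOC)cc(OCOC)cc3O2)c1OCOC.[Na+] | intermediate
25 | (2S)-2-[3-geranyl-2,4-bis(methoxymethoxy)phenyl]-5,7-bis(methoxymethoxy)chroman-4-one | CC(C)=CCC/C(C)=C/Cc1c(OCOC)ccc([C@@H]2CC(=O)c3c(OCOC)cc(OCOC)cc3O2)c1OCOC | intermediate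
26 | sanggenol A, (2S)-2-[3-geranyl-2,4-dihydroxyphenyl]-5,7-dihydroxychroman-4-one | CC(C)=CCC/C(C)=C/Cc1c(O)ccc([C@@H]2CC(=O)c3c(O)cc(O)cc3O2)c1O | target

**Step count and risks**

Total step count: 11. Longest linear sequence: 7 steps (1, 2, 3, 4, 5, 10, 11); the aryne precursor branch (6–9) joins at step 10.

Steps most likely to fail:

Step 10 (Proposed new method). What may go wrong:
- the aryl carbanion may be protonated before it acylates, for example by intramolecular proton transfer from C3–H;
- the alkoxide may undergo retro-aldol cleavage;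
- the aryne may be consumed by ene reaction with the geranyl alkenes.

The fallback sets out from 11 and 20 and returns at 25, making the same two bonds in two known operations. Aryne O–H insertion under protic conditions (11, 20, KF, 18-crown-6, THF, rt, no NaH) should give the aryl ether (3S)-3-[3,5-bis(methoxymethoxy)phenoxy]-3-[3-geranyl-2,4-bis(methoxymethoxy)phenyl]-1-(morpholin-4-yl)propan-1-one F1 with retention at C2. Electrophilic activation of the amide (Tf2O, 2-chloropyridine, CH2Cl2, −78→0 °C) then closes the same C4–C4a bond by an intramolecular Vilsmeier–Haack-type Friedel–Crafts acylation of the phloroglucinol ring. Either carbon ortho to the ether oxygen gives the same product. The resulting cyclic iminium triflate F2 is not isolated and is hydrolysed with aqueous NaHCO3 to 25.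

Step 11. What may go wrong:
- configuration at C2 may be lost by acid-induced ionisation of the benzylic C2–O1 bond once the 2'- and 4'-hydroxyls are free;
- ring C may open reversibly.

The fallback sets out from 25 and returns at 26. Deprotection without regard to configuration (HCl, MeOH, 50 °C) gives (±)-sanggenol A F3. Ring C is opened with cold aqueous KOH and the solution is acidified quickly at 0 °C to give (E)-2',4',6',2,4-pentahydroxy-3-geranylchalcone F4. A chalcone isomerase (an intramolecular lyase, EC 5.5.1.6) in phosphate buffer at pH 7.5 and 25 °C then re-closes ring C by enantioselective oxa-Michael addition to the (2S)-flavanone 26.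

Step 3. What may go wrong: lateral deprotonation at the benzylic-allylic CH2 of the geranyl group, which is flanked by two OMOM groups, may compete with ring lithiation.

The fallback sets out from 2 and returns at 7, fixing the position by halogen instead. Bromination of 2 (NBS, MeCN, 0 °C) gives 1-bromo-2,4-bis(methoxymethoxy)benzene F5. Deprotonation between the two OMOM groups with lithium 2,2,6,6-tetramethylpiperidide (THF, −78 °C) gives the 3-lithio species F6 (not isolated). Allylation with 3 (CuBr·SMe2 cat.) gives 1-bromo-3-geranyl-2,4-bis(methoxymethoxy)benzene F7. Bromine–lithium exchange (n-BuLi, THF, −78 °C) then generates aryllithium 6 regiospecifically, and methyl chloroformate converts it to 7.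

Further compounds
F1 | step 10 | (3S)-3-[3,5-bis(methoxymethoxy)phenoxy]-3-[3-geranyl-2,4-bis(methoxymethoxy)phenyl]-1-(morpholin-4-yl)propan-1-one | CC(C)=CCC/C(C)=C/Cc1c(OCOC)ccc([C@@H](Oc2cc(OCOC)cc(OCOC)c2)CC(=O)N2CCOCC2)c1OCOC
F2 | step 10 | 4-[(2S)-2-[3-geranyl-2,4-bis(methoxymethoxy)phenyl]-5,7-bis(methoxymethoxy)chroman-4-ylidene]morpholin-4-ium triflate | CC(C)=CCC/C(C)=C/Cc1c(OCOC)ccc([C@@H]2CC(=[N+]3CCOCC3)c3c(OCOC)cc(OCOC)cc3O2)c1OCOC.[O-]S(=O)(=O)C(F)(F)F
F3 | step 11 | (±)-sanggenol A | CC(C)=CCC/C(C)=C/Cc1c(O)ccc(C2CC(=O)c3c(O)cc(O)cc3O2)c1O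
F4 | step 11 | (E)-2',4',6',2,4-pentahydroxy-3-geranylchalcone | CC(C)=CCC/C(C)=C/Cc1c(O)ccc(/C=C/C(=O)c2c(O)cc(O)cc2O)c1O
F5 | step 3 | 1-bromo-2,4-bis(methoxymethoxy)benzene | COCOc1ccc(Br)c(OCOC)c1
F6 | step 3 | 3-lithio-1-bromo-2,4-bis(methoxymethoxy)benzene | [Li]c1c(OCOC)ccc(Br)c1OCOC
F7 | step 3 | 1-bromo-3-geranyl-2,4-bis(methoxymethoxy)benzene | CC(C)=CCC/C(C)=C/Cc1c(OCOC)ccc(Br)c1OCOC
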